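The earlier runs and the new flask are calculated for an exercise.

Per minute, the runs below lose a steady share of their substrate, and you want that share for the new flask.

common to all: substrate 0.20 M

|  | acid | scavenger | remark | time |
|---|---|---|---|---|
| south-west | 0.010 M | 0.20 M | run made earlier |  |
| south | 0.040 M | 0.20 M | run made earlier |  |
| flask | 0.0200 M | 0.200 M |  | 40 min |

| run | time / min | substrate / % | target / % |
|---|---|---|---|
| south-west | 3.00 | 91 | 5 |
| south-west | 10.0 | 74 | 24 |
| south-west | 15.0 | 65 | 37 |
| south-west | 25.0 | 50 | 46 |
| south-west | 40.0 | 29 | 65 |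
| south-west | 50.0 | 26 | 69 |
| south | 8.00 | 44 | 52 |
| south | 15.0 | 23 | 73 |
| south | 25.0 | 11 | 87 |
| south | 30.0 | 4 | 86 |
| south | 40.0 | 2 | 87 |
| south | 50.0 | 0 | 89 |

(readings scatter by 2 percentage points)

- part of the substrate that has reacted at 40 min
- pH of the solution at 40 min

One thing looks wrong at first. By 40.0 min the south-west run has turned 0.142 M of substrate with [acid] = 0.010 M, far more than the acid charged. Yet the share read from that run hardly moves: 0.0277 min⁻¹ up to 25.0 min and 0.0269 min⁻¹ up to 50.0 min. So the acid comes back after each turn, as a catalyst, and the south-west run reads as pseudo-first-order.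

The south run reads 0.0980 min⁻¹. A straight line in [acid] between the two readings gives 0.0511 min⁻¹ for this flask: that is my estimate, with the scatter of the readings in it, of its loss constant, the share of the remaining substrate lost per minute. By my reckoning, 87.1% has reacted at 40 min.

The forecast says 88% reacted and pH 1.7, on the ground that “the free acid stays essentially constant”.

The flask gives 86.3% reacted and pH 1.70.

    substrate → weak acid + target (k = 1.30 × 10⁻⁴ s⁻¹)
    substrate + weak acid ⇌ idle adduct, settled at all times (K = 2.70 M⁻¹)
    2 substrate → homo dimer (k = 8.30 × 10⁻⁶ M⁻¹ s⁻¹)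
    substrate + acid → weak acid + acid + target (k = 0.0350 M⁻¹ s⁻¹)
    weak acid + scavenger → scavenged by-product (k = 0.300 M⁻¹ s⁻¹)
    target → over-reaction product (k = 5.50 × 10⁻⁵ s⁻¹)
    weak acid ⇌ conjugate base + acid, settled at all times (K = 1.60 × 10⁻⁷ M)

At 11.8 min in this flask, weak acid has a half-life against scavenger of 0.33 min, far shorter than the 17 min of substrate by its acid step, and at 40.0 min weak acid stands at 0.00251 M, free acid at 100% of its charge, with 15% of the scavenger left. Carried to the same flask read at 10 min, the loss constant of 0.0511 min⁻¹ gives 40.0% reacted, and that neighbour stands at 39.5%.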